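**Assumption:** The target has no stereocentre or stereogenic double bond, so it is achiral and needs no enantiocontrol. I read the side chain as unbranched C22 (n-docosyl), giving C29H50O4.

## Retrosynthetic overview
1. Target 6 comes from selective hydrolysis of the crowded C2 vinylogous methyl ester of 3-docosyl-2,5-dimethoxy-1,4-benzoquinone 5.
2. Quinone 5 comes from oxidative demethylation of 3-docosyl-1,2,4,5-tetramethoxybenzene 4. The mirror symmetry of 4 makes both possible para-quinones identical.
3. Arene 4 comes from an aryl C–alkyl C disconnection: ortho-lithiated 1,2,4,5-tetramethoxybenzene 1 plus 1-bromodocosane 2.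
4. No ring is formed. The only ring, the six-membered carbocycle, is bought as arene 1.

## Route

Step 1
Reactants: 1 1,2,4,5-tetramethoxybenzene; 2 1-bromodocosane
Product: 4 3-docosyl-1,2,4,5-tetramethoxybenzene, via tetramethoxyphenyllithium 3 (not isolated)
Conditions: n-BuLi (1.1 equiv), THF, 0 °C → rt, 1 h; then DMPU, 2 in THF, 0 °C → rt, 16 h
Reagents that add atoms: none
Why: Directed ortho-metalation removes one of the two equivalent ring protons, each flanked by two OMe groups, and the aryllithium is then alkylated by SN2 on the primary bromide with DMPU breaking up aggregates; no stereocentre is formed.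

Step 2
Reactants: 4 3-docosyl-1,2,4,5-tetramethoxybenzene
Product: 5 3-docosyl-2,5-dimethoxy-1,4-benzoquinone
Conditions: CAN (2.5 equiv), MeCN/CH2Cl2/H2O, 0 °C → rt, 1 h
Reagents that add atoms: water, O
Why: CAN oxidative demethylation of a 1,4-dimethoxyarene (two one-electron oxidations with ipso attack of water) gives the p-quinone, both para OMe pairs of symmetric 4 lead to the same product, and the saturated chain and remaining ethers are untouched; no stereocentre is formed.

Step 3
Reactants: 5 3-docosyl-2,5-dimethoxy-1,4-benzoquinone
Product: 6 3-docosyl-2-hydroxy-5-methoxy-1,4-benzoquinone (target)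
Conditions: 70% aq HClO4, CH2Cl2/1,4-dioxane, rt, 2–4 h (TLC control)
Reagents that add atoms: water, O
Why: In this acid-catalysed addition–elimination hydrolysis of a vinylogous ester, the C2-OMe wedged between the chain and C1=O is twisted out of conjugation and cleaves much faster than the planar C5-OMe, a selectivity established for the C11–C15 homologues; no stereocentre is formed.

## Compound list
1 | 1,2,4,5-tetramethoxybenzene | COc1cc(OC)c(OC)cc1OC | starting material
2 | 1-bromodocosane | CCCCCCCCCCCCCCCCCCCCCCBr | starting material
3 | 2,3,5,6-tetramethoxyphenyllithium | [Li]c1c(OC)c(OC)cc(OC)c1OC | intermediate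
4 | 3-docosyl-1,2,4,5-tetramethoxybenzene | CCCCCCCCCCCCCCCCCCCCCCc1c(OC)c(OC)cc(OC)c1OC | intermediate
5 | 3-docosyl-2,5-dimethoxy-1,4-benzoquinone | CCCCCCCCCCCCCCCCCCCCCCC1=C(OC)C(=O)C=C(OC)C1=O | intermediate
6 | 3-docosyl-2-hydroxy-5-methoxy-1,4-benzoquinone | CCCCCCCCCCCCCCCCCCCCCCC1=C(O)C(=O)C=C(OC)C1=O | target

Total step count: 3. Longest linear sequence: 3 steps (1 → 4 → 5 → 6).

## Steps most likely to fail, with fallbacks

**Step 3 (highest risk).** In the two-phase acid medium the waxy substrate may give a mixture of 6, its regioisomer and the fully hydrolysed quinone. The fallback sets out from 5 and comes back at 6. Both ethers are cleaved on purpose and one methyl is then put back. Compound 5 is heated with 2 M aq NaOH in EtOH/THF and acidified with HCl to give 3-docosyl-2,5-dihydroxy-1,4-benzoquinone F1. F1 is then refluxed in MeOH/CHCl3 with catalytic H2SO4, a Fischer-type etherification of a vinylogous acid. Methanol adds at the unhindered C5 next to C6–H and not at the chain-shielded C2, which gives 6. Any over-methylated material is simply 5 and is recycled.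

**Step 1.** SN2 of a doubly ortho-substituted aryllithium on a C22 bromide can be slow, and E2 or Li–Br exchange can compete. The fallback sets out from 1 (through the same aryllithium 3) and comes back at 4. The C–C bond is made by carbonyl addition instead of substitution. Commercial 1-docosanol is oxidised (TEMPO cat., PhI(OAc)2, CH2Cl2) to docosanal F2. Aryllithium 3, generated from 1 with n-BuLi, is added to F2 at −78 °C and quenched with water to give racemic 1-(2,3,5,6-tetramethoxyphenyl)docosan-1-ol F3. Ionic hydrogenation (Et3SiH, TFA, CH2Cl2, 0 °C) removes the benzylic OH, erases the temporary stereocentre and delivers 4.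

**Step 2.** The lipid is poorly soluble in aqueous MeCN, and CAN can give dimeric quinones, nitration or side-chain oxidation. The fallback sets out from 1 and comes back at 5, with the order of events reversed. Compound 1 is oxidised with CAN in MeCN/H2O to the small, soluble 2,5-dimethoxy-1,4-benzoquinone F4. A docosyl radical is then generated from tricosanoic acid (AgNO3 cat., (NH4)2S2O8, MeCN/H2O, 70 °C; Minisci-type decarboxylative alkylation). It adds to one of the two equivalent C–H positions of F4 to give 5, bypassing 4 altogether.

## Further compounds
F1 | step 3 | 3-docosyl-2,5-dihydroxy-1,4-benzoquinone | CCCCCCCCCCCCCCCCCCCCCCC1=C(O)C(=O)C=C(O)C1=O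
F2 | step 1 | docosanal | CCCCCCCCCCCCCCCCCCCCCC=O
F3 | step 1 | racemic 1-(2,3,5,6-tetramethoxyphenyl)docosan-1-ol | CCCCCCCCCCCCCCCCCCCCCC(O)c1c(OC)c(OC)cc(OC)c1OC
F4 | step 2 | 2,5-dimethoxy-1,4-benzoquinone | COC1=CC(=O)C(OC)=CC1=O
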